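**Plan**

- The target is a chalcone whose only stereocentre is a secondary allylic carbinol carbon, bonded to the benzylic CH2 of ring B and to C2 of an isopropenyl group. That carbon is the adduct of an arylacetaldehyde and a 2-propenyl metal.
- Retrosynthetic cuts, in order: the two phenolic methoxymethyl (MOM) ethers; the enone C=C bond (Claisen–Schmidt), which separates the ring A ketone from the ring B aldehyde; the carbinol–isopropenyl C–C bond; the allyl C=C (to the arylacetaldehyde); the aryl–allyl bond on ring B and the aryl–prenyl bond on ring A.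
- Forward: no ring is formed. The ring B side chain is grown first (O-allyl, C-allyl, CH2CHO, carbinol), the ring A ketone is prenylated separately, the halves are joined by aldol condensation, and the MOM groups are removed last.
- Stereochemistry: the R centre comes from ligand-controlled addition of the 2-propenyl group to the Si face of the aldehyde in a catalytic asymmetric nickel/chromium coupling. The E alkene comes from the dehydration step of the condensation.

Key step: step 6

Remark: the ligand antipode in step 6 is taken as the one whose chromium complex delivers the 2-propenyl group to the Si face of the aldehyde (R carbinol); this assignment should be confirmed on the first batch by Mosher ester analysis.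

**Route**

Step 1
Reactants: 1 4-hydroxybenzaldehyde; 2 allyl bromide
Product: 3 4-(prop-2-enyloxy)benzaldehyde
Conditions: K2CO3, acetone, reflux
Reagents that add atoms: none
Why: Williamson etherification of an acidic para-formyl phenol with an allylic bromide under carbonate base is routine and leaves the aldehyde untouched.

Step 2
Reactants: 3 4-(prop-2-enyloxy)benzaldehyde
Product: 4 4-hydroxy-3-(prop-2-enyl)benzaldehyde
Conditions: N,N-diethylaniline, 210 °C (sealed vessel)
Reagents that add atoms: none
Why: Aromatic Claisen rearrangement, a [3,3] shift to the free ortho carbon followed by tautomerisation, with the para position blocked by the formyl group so that only the ortho-allyl phenol can form.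

Step 3
Reactants: 4 4-hydroxy-3-(prop-2-enyl)benzaldehyde
Product: 5 4-(methoxymethoxy)-3-(prop-2-enyl)benzaldehyde
Conditions: MOMCl, K2CO3, acetone, 0 °C → rt
Reagents that add atoms: chloromethyl methyl ether, COCCl
Why: O-alkylation of the phenoxide with MOMCl (Williamson-type) masks the phenol, which would otherwise deactivate the aldehyde as its phenoxide in step 10 and interfere with steps 5 and 6.

Step 4
Reactants: 5 4-(methoxymethoxy)-3-(prop-2-enyl)benzaldehyde
Product: 6 2-[4-(methoxymethoxy)-3-(prop-2-enyl)phenyl]-1,3-dioxolane
Conditions: 1,2-bis(trimethylsilyloxy)ethane, TMSOTf (cat.), CH2Cl2, −78 °C; pyridine quench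
Reagents that add atoms: 1,2-bis(trimethylsilyloxy)ethane, C[Si](C)(C)OCCO[Si](C)(C)C
Why: Noyori acetalisation is aprotic and runs at low temperature, so the aryl aldehyde should become the dioxolane without exchange of the MOM acetal, leaving only one free aldehyde in step 6.

Step 5
Reactants: 6 2-[4-(methoxymethoxy)-3-(prop-2-enyl)phenyl]-1,3-dioxolane
Product: 8 2-[5-(1,3-dioxolan-2-yl)-2-(methoxymethoxy)phenyl]acetaldehyde, via vicinal diol 7 (not isolated)
Conditions: OsO4 (cat.), NaIO4, 2,6-lutidine, dioxane/H2O (3:1), rt; crude aldehyde used at once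
Reagents that add atoms: OsO4, O=[Os](=O)(=O)=O (delivers the carbonyl oxygen and is regenerated by NaIO4, [Na+].[O-]I(=O)(=O)=O)
Why: Lemieux–Johnson cleavage dihydroxylates the only alkene and cleaves the diol with periodate, and the lutidine buffer keeps the medium neutral so that the dioxolane and MOM ether survive and the aldehyde is not over-oxidised.

Step 6
Reactants: 8 2-[5-(1,3-dioxolan-2-yl)-2-(methoxymethoxy)phenyl]acetaldehyde; 9 2-bromopropene
Product: 11 (2R)-1-[5-(1,3-dioxolan-2-yl)-2-(methoxymethoxy)phenyl]-3-methylbut-3-en-2-ol, via zirconium alkoxide 10 (not isolated)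
Conditions: CrCl2 (10 mol%), chiral N-[2-(4-isopropyl-4,5-dihydrooxazol-2-yl)phenyl]sulfonamide ligand (11 mol%), 1,8-bis(dimethylamino)naphthalene (11 mol%), NiCl2(2,9-dimethyl-1,10-phenanthroline) (2 mol%), Mn powder (2 equiv), Cp2ZrCl2 (1.2 equiv), LiCl (2 equiv), MeCN, rt; aq. NaHCO3 work-up
Reagents that add atoms: none
Why: Zerovalent nickel, formed in situ from the NiCl2 complex, inserts into the C–Br bond of 9 and passes the 2-propenyl group to trivalent chromium bearing the deprotonated sulfonamide–oxazoline ligand; this alkenylchromium adds to the chromium-bound aldehyde through a closed transition state, Cp2ZrCl2 takes the alkoxide off chromium as 10, and Mn returns chromium to the divalent state. The closest known reaction type is the catalytic asymmetric nickel/chromium (Nozaki–Hiyama–Kishi) coupling of 2-haloalkenes with α-unbranched aliphatic aldehydes. No ring closes; one C–C bond forms between the carbinol carbon and C2 of the isopropenyl group. The aldehyde has no resident stereocentre, so the new centre is set by the chiral ligand on chromium alone, its antipode being chosen for Si-face addition, which gives R. The step needs chemoselectivity for one aldehyde and freedom from enolisation: the aryl aldehyde is masked as the dioxolane, and the non-basic alkenylchromium in a near-neutral medium should not deprotonate the arylacetaldehyde. Cp2ZrCl2 is used in place of Me3SiCl to avoid silyl enol ether formation.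

Step 7
Reactants: 11 (2R)-1-[5-(1,3-dioxolan-2-yl)-2-(methoxymethoxy)phenyl]-3-methylbut-3-en-2-ol
Product: 12 3-[(2R)-2-hydroxy-3-methylbut-3-enyl]-4-(methoxymethoxy)benzaldehyde
Conditions: PPTS (0.2 equiv), THF/H2O (4:1), 40 °C
Reagents that add atoms: water, O
Why: Acetal hydrolysis of the dioxolane goes through a benzylic, para-alkoxy-stabilised oxocarbenium ion and should be far faster than cleavage of the aryl MOM ether or ionisation of the allylic alcohol under this weak acid, so the stereocentre is untouched.

Step 8
Reactants: 13 2,4-dihydroxyacetophenone; 14 prenyl bromide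
Product: 15 1-[2,4-dihydroxy-3-(3-methylbut-2-enyl)phenyl]ethanone
Conditions: KOH (10% aq.), 0 °C → rt; chromatographic separation from the 5-prenyl and O-prenyl isomers
Reagents that add atoms: none
Why: C-alkylation of the ambident resorcinol-type phenoxide in water, where solvation of oxygen favours attack through carbon, places the prenyl group on the doubly activated carbon between the two oxygens.

Step 9
Reactants: 15 1-[2,4-dihydroxy-3-(3-methylbut-2-enyl)phenyl]ethanone
Product: 16 1-[2-hydroxy-4-(methoxymethoxy)-3-(3-methylbut-2-enyl)phenyl]ethanone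
Conditions: MOMCl (1.1 equiv), K2CO3, acetone, 0 °C → rt
Reagents that add atoms: chloromethyl methyl ether, COCCl
Why: Selective Williamson-type etherification, since the 2-hydroxyl is hydrogen-bonded to the acetyl carbonyl and far less nucleophilic than the 4-hydroxyl.

Step 10
Reactants: 12 3-[(2R)-2-hydroxy-3-methylbut-3-enyl]-4-(methoxymethoxy)benzaldehyde; 16 1-[2-hydroxy-4-(methoxymethoxy)-3-(3-methylbut-2-enyl)phenyl]ethanone
Product: 17 (2E)-3-{3-[(2R)-2-hydroxy-3-methylbut-3-enyl]-4-(methoxymethoxy)phenyl}-1-[2-hydroxy-4-(methoxymethoxy)-3-(3-methylbut-2-enyl)phenyl]prop-2-en-1-one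
Conditions: KOH (50% aq.), EtOH, 0 °C → rt
Reagents that add atoms: none
Why: Claisen–Schmidt condensation, in which the acetophenone enolate adds to the non-enolisable aryl aldehyde and E1cB loss of water gives the E enone, while the carbinol centre has no acidic hydrogen and cannot epimerise.

Step 11
Reactants: 17 the bis-MOM chalcone
Product: 18 (2E)-1-[2,4-dihydroxy-3-(3-methylbut-2-enyl)phenyl]-3-{4-hydroxy-3-[(2R)-2-hydroxy-3-methylbut-3-enyl]phenyl}prop-2-en-1-one (CNP0387177.2)
Conditions: HCl (3 M aq.), MeOH, rt → 40 °C, stopped as soon as conversion is complete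
Reagents that add atoms: none
Why: Acid-catalysed acetal exchange with methanol removes both aryl MOM ethers under conditions mild enough that the prenyl group, the enone and the secondary allylic alcohol should not ionise or cyclise.

**Compound list**

1 | 4-hydroxybenzaldehyde | O=Cc1ccc(O)cc1 | starting material
2 | allyl bromide | C=CCBr | starting material
3 | 4-(prop-2-enyloxy)benzaldehyde | C=CCOc1ccc(C=O)cc1 | intermediate
4 | 4-hydroxy-3-(prop-2-enyl)benzaldehyde | C=CCc1cc(C=O)ccc1O | intermediate
5 | 4-(methoxymethoxy)-3-(prop-2-enyl)benzaldehyde | C=CCc1cc(C=O)ccc1OCOC | intermediate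
6 | 2-[4-(methoxymethoxy)-3-(prop-2-enyl)phenyl]-1,3-dioxolane | C=CCc1cc(C2OCCO2)ccc1OCOC | intermediate
7 | 3-[5-(1,3-dioxolan-2-yl)-2-(methoxymethoxy)phenyl]propane-1,2-diol (racemic, not isolated) | OCC(O)Cc1cc(C2OCCO2)ccc1OCOC | intermediate
8 | 2-[5-(1,3-dioxolan-2-yl)-2-(methoxymethoxy)phenyl]acetaldehyde | O=CCc1cc(C2OCCO2)ccc1OCOC | intermediate
9 | 2-bromopropene | C=C(C)Br | starting material
10 | chlorobis(cyclopentadienyl)zirconium alkoxide of (2R)-1-[5-(1,3-dioxolan-2-yl)-2-(methoxymethoxy)phenyl]-3-methylbut-3-en-2-ol (not isolated) | C=C(C)[C@H](O[Zr](Cl)(C1C=CC=C1)C1C=CC=C1)Cc1cc(C2OCCO2)ccc1OCOC | intermediate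
11 | (2R)-1-[5-(1,3-dioxolan-2-yl)-2-(methoxymethoxy)phenyl]-3-methylbut-3-en-2-ol | C=C(C)[C@H](O)Cc1cc(C2OCCO2)ccc1OCOC | intermediate
12 | 3-[(2R)-2-hydroxy-3-methylbut-3-enyl]-4-(methoxymethoxy)benzaldehyde | C=C(C)[C@H](O)Cc1cc(C=O)ccc1OCOC | intermediate
13 | 2,4-dihydroxyacetophenone | CC(=O)c1ccc(O)cc1O | starting material
14 | prenyl bromide (1-bromo-3-methylbut-2-ene) | CC(C)=CCBr | starting material
15 | 1-[2,4-dihydroxy-3-(3-methylbut-2-enyl)phenyl]ethanone | CC(=O)c1ccc(O)c(CC=C(C)C)c1O | intermediate
16 | 1-[2-hydroxy-4-(methoxymethoxy)-3-(3-methylbut-2-enyl)phenyl]ethanone | CC(=O)c1ccc(OCOC)c(CC=C(C)C)c1O | intermediate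
17 | (2E)-3-{3-[(2R)-2-hydroxy-3-methylbut-3-enyl]-4-(methoxymethoxy)phenyl}-1-[2-hydroxy-4-(methoxymethoxy)-3-(3-methylbut-2-enyl)phenyl]prop-2-en-1-one | C=C(C)[C@H](O)Cc1cc(/C=C/C(=O)c2ccc(OCOC)c(CC=C(C)C)c2O)ccc1OCOC | intermediate
18 | (2E)-1-[2,4-dihydroxy-3-(3-methylbut-2-enyl)phenyl]-3-{4-hydroxy-3-[(2R)-2-hydroxy-3-methylbut-3-enyl]phenyl}prop-2-en-1-one | C=C(C)[C@H](O)Cc1cc(/C=C/C(=O)c2ccc(O)c(CC=C(C)C)c2O)ccc1O | target

**Count**

Total steps: 11. Longest linear sequence: 9 steps (steps 1 to 7, then 10 and 11); steps 8 and 9 form the ring A branch.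

**Steps most likely to fail**

Step 6. The coupling may show incomplete enantioface control, slow oxidative addition of the alkenyl bromide, or enolisation and self-condensation of the arylacetaldehyde before it is consumed. The fallback makes the carbinol without any aldehyde and sets out from 6. Cross-metathesis with 2-methylbut-2-ene (second-generation Grubbs catalyst, RuCl2(=CHPh)(H2IMes)(PCy3), CH2Cl2, 40 °C) should give the prenyl arene 2-[4-(methoxymethoxy)-3-(3-methylbut-2-enyl)phenyl]-1,3-dioxolane F1. Shi epoxidation of the trisubstituted alkene (fructose-derived ketone catalyst of the antipode that leads to the R epoxide, Oxone (2KHSO5·KHSO4·K2SO4), K2CO3 buffer, MeCN/dimethoxymethane/H2O, 0 °C) should give 2-(3-{[(2R)-3,3-dimethyloxiran-2-yl]methyl}-4-(methoxymethoxy)phenyl)-1,3-dioxolane F2. Isomerisation of the epoxide with Et2Al(TMP) (from Et2AlCl and LiTMP, toluene, 0 °C) removes a methyl proton and opens the C–O bond at the quaternary carbon, leaving the secondary C–O bond and its configuration untouched, and should rejoin the route at 11.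

Step 8. The alkylation may show poor site selectivity: attack at the 5-position, O-alkylation and double alkylation compete with the wanted attack between the two oxygens. The fallback sets out from 13 and delivers the prenyl group intramolecularly. Alkylation of the non-chelated 4-hydroxyl with 3-chloro-3-methylbut-1-yne (K2CO3, KI, CuI cat., acetone, reflux) should give 1-{2-hydroxy-4-[(2-methylbut-3-yn-2-yl)oxy]phenyl}ethanone F3. Semi-hydrogenation (H2, Pd on CaCO3 poisoned with Pb(OAc)2, quinoline, EtOAc, rt) should give 1-{2-hydroxy-4-[(2-methylbut-3-en-2-yl)oxy]phenyl}ethanone F4. Aromatic Claisen rearrangement (N,N-diethylaniline, 140–180 °C) transposes the tertiary allyl ether into a prenyl group on the carbon between the two oxygens, the site favoured by the bond fixation of the chelated 2-hydroxyl, and should rejoin the route at 15.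

Step 11. Acid may close the liberated phenol onto the prenyl double bond, close the 2'-hydroxychalcone to the flavanone, or ionise the allylic alcohol before both MOM groups are gone. The fallback moves the acid step ahead of the condensation and sets out from 11 and 15. Treatment of 11 with HCl (2 M aq.) in THF at rt should remove dioxolane and MOM ether together, while neither prenyl group nor enone is present, and give 4-hydroxy-3-[(2R)-2-hydroxy-3-methylbut-3-enyl]benzaldehyde F5. Claisen–Schmidt condensation of this unprotected aldehyde with unprotected 15 in KOH (60% aq.)/EtOH at rt, which runs through the polyphenoxides, should then give 18 directly with no acid treatment at the end.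

**Further compounds**

F1 | step 6 | 2-[4-(methoxymethoxy)-3-(3-methylbut-2-enyl)phenyl]-1,3-dioxolane | CC(C)=CCc1cc(C2OCCO2)ccc1OCOC
F2 | step 6 | 2-(3-{[(2R)-3,3-dimethyloxiran-2-yl]methyl}-4-(methoxymethoxy)phenyl)-1,3-dioxolane | CC1(C)O[C@@H]1Cc1cc(C2OCCO2)ccc1OCOC
F3 | step 8 | 1-{2-hydroxy-4-[(2-methylbut-3-yn-2-yl)oxy]phenyl}ethanone | CC(=O)c1ccc(OC(C)(C)C#C)cc1O
F4 | step 8 | 1-{2-hydroxy-4-[(2-methylbut-3-en-2-yl)oxy]phenyl}ethanone | CC(=O)c1ccc(OC(C)(C)C=C)cc1O
F5 | step 11 | 4-hydroxy-3-[(2R)-2-hydroxy-3-methylbut-3-enyl]benzaldehyde | C=C(C)[C@H](O)Cc1cc(C=O)ccc1O
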